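**Retrosynthetic overview**

1. (M)-Bisoflavolin C comes from its 7,4',4'''-tri-O-methyl ether by a final global BBr3 demethylation (the 7''-OH is already free).
2. The lower pyranone ring is closed last. Its C4''–C4a'' bond comes from an intramolecular Friedel–Crafts acylation; its O1''–C2'' bond comes from an atroposelective, desymmetrising O-vinylation of a prochiral 2-arylresorcinol with an α-aryl-β-tosyloxyacrylate, and this C–O bond formation sets the (M) axis.
3. The C3'–C8'' biaryl bond is made before that, while the axis is still stereochemically silent, by one-pot borylation/Suzuki coupling of a 3'-bromoisoflavone with 2-bromoresorcinol.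
4. The upper isoflavone is built first from 3-methoxyphenol and (3-bromo-4-methoxyphenyl)acetic acid. Ring order: upper pyranone, then biaryl, then lower pyranone.

Assumptions: the biaryl axis cannot be written in these SMILES (as in the target SMILES given), so it is carried in the names; the axis is taken to be configurationally stable below about 40 °C once its ortho oxygens are differentiated, so every step after step 4 runs at or below 20 °C; the sense of induction of the new catalyst cannot be predicted, so the pseudoenantiomer (quinidinium or quininium salt) that delivers ether 12 is identified from the first run.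

**Step 1**
Reactants: 1 3-methoxyphenol; 2 (3-bromo-4-methoxyphenyl)acetic acid
Product: 4 3-(3-bromo-4-methoxyphenyl)-7-methoxy-4H-chromen-4-one, via deoxybenzoin 3 (not isolated)
Conditions: BF3·OEt2 (neat, as solvent), 85 °C; then DMF, MsCl, 50 → 80 °C
Reagents that add atoms: N,N-dimethylformamide, CN(C)C=O
Why: Friedel–Crafts (Fries-type) C-acylation ortho to the free OH and para to OMe is steered by the BF2 chelate of the ortho-hydroxy ketone, and the chelated enol is then formylated by the DMF/MsCl Vilsmeier reagent and closes to the chromone (one-pot deoxybenzoin isoflavone synthesis); no stereo-element is formed.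

**Step 2**
Reactants: 4 3-(3-bromo-4-methoxyphenyl)-7-methoxy-4H-chromen-4-one; 5 bis(pinacolato)diboron; 6 2-bromobenzene-1,3-diol (2-bromoresorcinol)
Product: 8 3-[3-(2,6-dihydroxyphenyl)-4-methoxyphenyl]-7-methoxy-4H-chromen-4-one, via pinacol boronate 7 (not isolated)
Conditions: Pd2(dba)3 (2 mol %), XPhos (8 mol %), KOAc, 1,4-dioxane, 100 °C; then 6, aq. K3PO4, 90 °C
Reagents that add atoms: none
Why: Miyaura borylation followed in the same pot by Suzuki–Miyaura coupling, where the bulky electron-rich XPhos ligand allows oxidative addition into the di-ortho-substituted bromoresorcinol; the product is achiral because the resorcinol ring is symmetric (two enantiotopic OH groups).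

**Step 3**
Reactants: 9 tert-butyl (4-methoxyphenyl)acetate
Product: 11 tert-butyl (Z)-2-(4-methoxyphenyl)-3-(tosyloxy)prop-2-enoate, via sodium enolate 10 (not isolated)
Conditions: NaH, HCO2Et, THF, 0 → 20 °C; then TsCl, 0 °C
Reagents that add atoms: ethyl formate, CCOC=O; p-toluenesulfonyl chloride, Cc1ccc(S(=O)(=O)Cl)cc1
Why: Crossed Claisen formylation gives the chelated sodium (Z)-enolate of the α-formyl ester, which is O-sulfonylated with retention of that geometry (enol tosylate formation); no stereocentre.

**Step 4**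
Reactants: 8 3-[3-(2,6-dihydroxyphenyl)-4-methoxyphenyl]-7-methoxy-4H-chromen-4-one; 11 tert-butyl (Z)-2-(4-methoxyphenyl)-3-(tosyloxy)prop-2-enoate
Product: 12 (M)-tert-butyl (Z)-3-{3-hydroxy-2-[2-methoxy-5-(7-methoxy-4-oxo-4H-chromen-3-yl)phenyl]phenoxy}-2-(4-methoxyphenyl)prop-2-enoate
Conditions: N-(9-anthracenylmethyl)quinidinium or N-(9-anthracenylmethyl)quininium chloride (10 mol %, pseudoenantiomer chosen for the required axis sense), K3PO4 (solid), toluene/CH2Cl2 (4:1), −20 °C
Reagents that add atoms: none
Why: Proposed new method: catalytic atroposelective desymmetrising vinylic substitution. Solid K3PO4 forms the mono-phenoxide of achiral 8, which enters the organic phase only as a tight ion pair with the chiral ammonium cation, whose free C9–OH hydrogen-bonds the acrylate carbonyl of 11. One of the two enantiotopic phenoxide oxygens adds to the β-carbon (oxa-Michael addition, stereodetermining); this C–O bond becomes O1''–C2'' of the lower pyranone and fixes the (M) axis. E1cB loss of tosylate with retention gives the Z vinyl ether, and faster second vinylation of the minor (P) ether to the achiral bis-ether raises the ee. The closest known reaction types are chiral-cation-directed (phase-transfer) atroposelective O-alkylation and desymmetrisation of biaryl phenols, and the achiral base-mediated addition–elimination of phenols on β-sulfonyloxy acrylates.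

**Step 5**
Reactants: 12 (M)-tert-butyl (Z)-3-{3-hydroxy-2-[2-methoxy-5-(7-methoxy-4-oxo-4H-chromen-3-yl)phenyl]phenoxy}-2-(4-methoxyphenyl)prop-2-enoate
Product: 14 (M)-7-hydroxy-8-[2-methoxy-5-(7-methoxy-4-oxo-4H-chromen-3-yl)phenyl]-3-(4-methoxyphenyl)-4H-chromen-4-one, via carboxylic acid 13 (not isolated)
Conditions: P2O5/MeSO3H (Eaton's reagent, as solvent), CH2Cl2 co-solvent, 0 → 20 °C
Reagents that add atoms: none
Why: Acid cleaves the tert-butyl ester to acrylic acid 13, whose acylium ion undergoes intramolecular Friedel–Crafts acylation at the only position the tether reaches (ortho to the vinyloxy oxygen, para to the free OH; Ruhemann-type chromone closure); the axis is not touched and keeps its (M) configuration at or below 20 °C.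

**Step 6**
Reactants: 14 (M)-7-hydroxy-8-[2-methoxy-5-(7-methoxy-4-oxo-4H-chromen-3-yl)phenyl]-3-(4-methoxyphenyl)-4H-chromen-4-one
Product: 15 (M)-bisoflavolin C
Conditions: BBr3, CH2Cl2, −78 → 20 °C; then H2O, 0 °C
Reagents that add atoms: none
Why: Lewis-acid aryl methyl ether cleavage (BBr3 demethylation, bromide SN2 at the three O-methyl groups of the boron-complexed ethers) frees the last three phenols while the chromone rings and the axis are unaffected at or below 20 °C.

**Compound list**

1 | 3-methoxyphenol | COc1cccc(O)c1 | starting material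
2 | (3-bromo-4-methoxyphenyl)acetic acid | COc1ccc(CC(=O)O)cc1Br | starting material
3 | 2-(3-bromo-4-methoxyphenyl)-1-(2-hydroxy-4-methoxyphenyl)ethan-1-one (deoxybenzoin, not isolated) | COc1ccc(C(=O)Cc2ccc(OC)c(Br)c2)c(O)c1 | intermediate
4 | 3-(3-bromo-4-methoxyphenyl)-7-methoxy-4H-chromen-4-one | COc1ccc2c(=O)c(-c3ccc(OC)c(Br)c3)coc2c1 | intermediate
5 | bis(pinacolato)diboron | CC1(C)OB(B2OC(C)(C)C(C)(C)O2)OC1(C)C | starting material
6 | 2-bromobenzene-1,3-diol (2-bromoresorcinol) | Oc1cccc(O)c1Br | starting material
7 | 7-methoxy-3-[4-methoxy-3-(4,4,5,5-tetramethyl-1,3,2-dioxaborolan-2-yl)phenyl]-4H-chromen-4-one (not isolated) | COc1ccc2c(=O)c(-c3ccc(OC)c(B4OC(C)(C)C(C)(C)O4)c3)coc2c1 | intermediate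
8 | 3-[3-(2,6-dihydroxyphenyl)-4-methoxyphenyl]-7-methoxy-4H-chromen-4-one (achiral, prochiral axis) | COc1ccc2c(=O)c(-c3ccc(OC)c(-c4c(O)cccc4O)c3)coc2c1 | intermediate
9 | tert-butyl (4-methoxyphenyl)acetate | COc1ccc(CC(=O)OC(C)(C)C)cc1 | starting material
10 | sodium (Z)-enolate of tert-butyl 2-(4-methoxyphenyl)-3-oxopropanoate (not isolated) | [Na+].[O-]/C=C(\C(=O)OC(C)(C)C)c1ccc(OC)cc1 | intermediate
11 | tert-butyl (Z)-2-(4-methoxyphenyl)-3-(tosyloxy)prop-2-enoate | COc1ccc(/C(C(=O)OC(C)(C)C)=C/OS(=O)(=O)c2ccc(C)cc2)cc1 | intermediate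
12 | (M)-tert-butyl (Z)-3-{3-hydroxy-2-[2-methoxy-5-(7-methoxy-4-oxo-4H-chromen-3-yl)phenyl]phenoxy}-2-(4-methoxyphenyl)prop-2-enoate; seen along the axis from the anisole ring with its OMe-bearing ortho carbon up, the vinyloxy-bearing carbon is on the left and the C–OH carbon on the right | COc1ccc(/C(C(=O)OC(C)(C)C)=C/Oc2cccc(O)c2-c2cc(-c3coc4cc(OC)ccc4c3=O)ccc2OC)cc1 | intermediate
13 | (M)-(Z)-3-{3-hydroxy-2-[2-methoxy-5-(7-methoxy-4-oxo-4H-chromen-3-yl)phenyl]phenoxy}-2-(4-methoxyphenyl)prop-2-enoic acid (not isolated; same axis sense as 12) | COc1ccc(/C(C(=O)O)=C/Oc2cccc(O)c2-c2cc(-c3coc4cc(OC)ccc4c3=O)ccc2OC)cc1 | intermediate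
14 | (M)-7-hydroxy-8-[2-methoxy-5-(7-methoxy-4-oxo-4H-chromen-3-yl)phenyl]-3-(4-methoxyphenyl)-4H-chromen-4-one; seen from the anisole ring with its OMe-bearing carbon up, C8a (ring oxygen) is on the left and C7–OH on the right | COc1ccc(-c2coc3c(-c4cc(-c5coc6cc(OC)ccc6c5=O)ccc4OC)c(O)ccc3c2=O)cc1 | intermediate
15 | (M)-bisoflavolin C, (M)-7-hydroxy-8-[2-hydroxy-5-(7-hydroxy-4-oxo-4H-chromen-3-yl)phenyl]-3-(4-hydroxyphenyl)-4H-chromen-4-one; seen from the upper phenol ring with C4'–OH up, C8a'' (ring oxygen) is on the left and C7''–OH on the right | O=c1c(-c2ccc(O)c(-c3c(O)ccc4c(=O)c(-c5ccc(O)cc5)coc34)c2)coc2cc(O)ccc12 | target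

**Step count and risks**

Total steps: 6. Longest linear sequence: 5 steps (1 → 2 → 4 → 5 → 6); step 3 is a one-step side branch.

The three steps most likely to fail:

Step 4 (the proposed new reaction). The risks are low enantioselectivity, bis-vinylation, and transfer of the tosyl group to the phenoxide instead of attack at carbon. The fallback uses known chemistry and obtains the axis by resolution instead of catalysis. It sets out from 8 and 11: K2CO3 in DMF at 0 °C with one equivalent of 11 (ordinary base-mediated addition–elimination of a phenol on a β-sulfonyloxy acrylate) gives racemic tert-butyl (Z)-3-{3-hydroxy-2-[2-methoxy-5-(7-methoxy-4-oxo-4H-chromen-3-yl)phenyl]phenoxy}-2-(4-methoxyphenyl)prop-2-enoate F1. Preparative supercritical-fluid chromatography on an immobilised amylose tris(3,5-dimethylphenylcarbamate) phase separates the atropisomers, and the (M) enantiomer, assigned by ECD, is 12, where the fallback comes back to the route.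

Step 2. The risks are slow oxidative addition into the electron-rich, di-ortho-substituted bromoresorcinolate, protodeborylation of 7, and attack of aqueous base on the chromone. The fallback keeps 4 as the electrophile and uses a protected, preformed nucleophile. It sets out from 4: Suzuki–Miyaura coupling with [2,6-bis(benzyloxy)phenyl]boronic acid, taken to be purchasable (Pd(OAc)2, SPhos, K3PO4, toluene/H2O, 90 °C), gives 3-{3-[2,6-bis(benzyloxy)phenyl]-4-methoxyphenyl}-7-methoxy-4H-chromen-4-one F2. Hydrogenolysis (H2 at 1 atm, Pd/C, EtOAc/MeOH, 20 °C) then removes both benzyl groups and comes back to the route at 8.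

Step 5. The risks are acid-promoted loss of the vinyl ether, intermolecular acylation, and erosion of ee in the strongly acidic medium. The fallback brings the C4'' carbon in at the nitrile oxidation level and closes the ring by an intramolecular Houben–Hoesch reaction (nitrilium ion, no ester cleavage, no dehydrating medium). It sets out from 8. (4-Methoxyphenyl)acetonitrile is treated as in step 3 (NaH, HCO2Et; then TsCl) and gives, through the sodium enolate of 2-(4-methoxyphenyl)-3-oxopropanenitrile F3, the tosylate (Z)-2-(4-methoxyphenyl)-3-(tosyloxy)prop-2-enenitrile F4 (any E isomer is carried along, since the geometry equilibrates under the acid of the ring closure). Coupling of 8 with F4 under the step 4 conditions gives (M)-(Z)-3-{3-hydroxy-2-[2-methoxy-5-(7-methoxy-4-oxo-4H-chromen-3-yl)phenyl]phenoxy}-2-(4-methoxyphenyl)prop-2-enenitrile F5. TfOH/TFA in CH2Cl2 at 0 °C closes the ring to (M)-7-hydroxy-4-imino-8-[2-methoxy-5-(7-methoxy-4-oxo-4H-chromen-3-yl)phenyl]-3-(4-methoxyphenyl)-4H-chromene F6 (as its triflate salt). Hydrolysis of the iminium on aqueous work-up (H2O, 40 °C) comes back to the route at 14.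

**Further compounds**

F1 | step 4 | racemic tert-butyl (Z)-3-{3-hydroxy-2-[2-methoxy-5-(7-methoxy-4-oxo-4H-chromen-3-yl)phenyl]phenoxy}-2-(4-methoxyphenyl)prop-2-enoate | COc1ccc(/C(C(=O)OC(C)(C)C)=C/Oc2cccc(O)c2-c2cc(-c3coc4cc(OC)ccc4c3=O)ccc2OC)cc1
F2 | step 2 | 3-{3-[2,6-bis(benzyloxy)phenyl]-4-methoxyphenyl}-7-methoxy-4H-chromen-4-one | COc1ccc2c(=O)c(-c3ccc(OC)c(-c4c(OCc5ccccc5)cccc4OCc4ccccc4)c3)coc2c1
F3 | step 5 | sodium (Z)-enolate of 2-(4-methoxyphenyl)-3-oxopropanenitrile | [Na+].[O-]/C=C(\C#N)c1ccc(OC)cc1
F4 | step 5 | (Z)-2-(4-methoxyphenyl)-3-(tosyloxy)prop-2-enenitrile | COc1ccc(/C(C#N)=C/OS(=O)(=O)c2ccc(C)cc2)cc1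
F5 | step 5 | (M)-(Z)-3-{3-hydroxy-2-[2-methoxy-5-(7-methoxy-4-oxo-4H-chromen-3-yl)phenyl]phenoxy}-2-(4-methoxyphenyl)prop-2-enenitrile | COc1ccc(/C(C#N)=C/Oc2cccc(O)c2-c2cc(-c3coc4cc(OC)ccc4c3=O)ccc2OC)cc1
F6 | step 5 | (M)-7-hydroxy-4-imino-8-[2-methoxy-5-(7-methoxy-4-oxo-4H-chromen-3-yl)phenyl]-3-(4-methoxyphenyl)-4H-chromene | COc1ccc(-c2coc3c(-c4cc(-c5coc6cc(OC)ccc6c5=O)ccc4OC)c(O)ccc3c2=N)cc1
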